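Late in a run, the quantity to read here is a ratio of the partners, not a yield. The flasks, the earlier runs and the questions are these:

| flask | D | X | remark | time |
|---|---|---|---|---|
| eta | 0.80 M | 0.38 M | run made earlier |  |
| delta | 0.80 M | 0.28 M | run made earlier |  |
| ash | 1.5 M | 0.560 M |  | 12 h |
| larch | 1.2 M | 0.560 M |  | 12 h |
| oak | 0.80 M | 0.560 M |  | 12 h |
| birch | 0.40 M | 0.560 M |  | 12 h |
| alder | 0.50 M | 0.560 M |  | 12 h |

| run | time / h | Q / % | D / % |
|---|---|---|---|
| eta | 0.200 | 3 | 98 |
| eta | 0.333 | 7 | 93 |
| eta | 0.500 | 10 | 89 |
| eta | 0.833 | 14 | 85 |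
| eta | 1.33 | 23 | 79 |
| eta | 2.50 | 26 | 74 |
| delta | 0.417 | 6 | 92 |
| delta | 0.833 | 10 | 87 |
| delta | 1.33 | 15 | 85 |
| delta | 1.50 | 21 | 81 |
| delta | 2.00 | 16 | 83 |
| delta | 2.50 | 21 | 81 |

(scatter of a reading: 1.5 percentage points)



- the flasks by amount of Q, in percent of the D charged, highest first, at 12 h (ash / larch / oak / birch / alder)
- the amount of Q, in percent of the D charged of the flask you put first, at 12 h
- the amount of Q, in percent of the D charged of the flask you put last, at 12 h

Q is D with one ligand exchanged, so each X that enters is taken here to release one ligand, L, which no run measured. In the last eta row, Q and D add to 100 %. The balance of X, in molar, therefore reads: X left equals X charged minus Q, and L equals Q. That row gives 0.425 for the exchange quotient Γ, which is L times Q over D times X.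

Down the eta table, Γ reads 0.0688 at 0.833 h, then 0.273 at 1.33 h, then 0.425 at 2.50 h. These readings still climb to the last row, though each carries the scatter of Q. The delta run ends at 0.389. These last rows are therefore taken as a floor for 12 h, not as a plateau.

Putting the X balance into Γ = 0.425 gives birch 46.3 % and ash 22.3 %. In ash, X is the limiting reagent, and its charge is 37.3 % of the D, which caps Q there. Birch has more X per D than ash, so the order runs from least D to most. The reckoning commits to that order, to birch above its floor, and to ash between its floor and its cap.

The forecast reads birch > alder > oak > larch > ash, the same order as this reckoning, and puts birch at 45 % and ash at 25 %, where this reckoning gives bounds: “Relaxation takes about 1 h, so 12 h is fully equilibrated”.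

The flasks stand birch > alder > oak > larch > ash, with birch at 58.0 % and ash at 28.4 %.

    Q → G (k = 3.40 × 10⁻⁴ /h)
    Q + X ⇌ L + Z (K = 89.0, k = 0.0570 /M/h)
    D + X ⇌ L + Q (K = 2.70, k = 0.640 /M/h)
    Z + X ⇌ L + E (K = 3.70, k = 0.870 /M/h)
    E + X ⇌ L + J (K = 3.50, k = 0.140 /M/h)

In birch at 12 h, L is 0.338 M while Q holds 0.232 M, and the difference stands in Z, E, J and G. With L as it stood, Γ is 2.78 in birch and 2.80 in ash, against 0.425 in the last eta row. A flask like ash but charged with 0.38 M of D holds 58.9 % of Q, and its Γ is 2.76.

Readings and results are simulated for substances that don't exist; noise was put on by code.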